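A direct plan would hang the chain on a three-carbon acceptor: 2-phenylethyl acrylate A1 would come from acid-catalysed esterification, docos-1-ene A2 from Li2CuCl4-catalysed coupling of 1-bromooctadecane A3 with but-3-enylmagnesium bromide A4, and A2 would be hydroborated to 9-docosyl-9-BBN A5, which would be added 1,4 to A1 under CuCl–carbene catalysis.
Its weakest step would be this final conjugate addition of A5 to A1: a β-unsubstituted acrylate is unproven as acceptor for alkyl-9-BBN reagents, the copper enolate and traces of oxygen with the borane would both start oligomerisation of A1, and the untested reaction would stand last, where both fragments are lost with it.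
Next would be the alkyl–alkyl coupling of A3 with A4 to give A2: a stoichiometric Grignard step would be spent on joining two pieces of plain hydrocarbon whose alkene serves only as a handle for boron, and waxy homocoupled or isomerised hydrocarbons would be hard to remove.
Third would be the making and distilling of A1, a polymerisable monomer whose ester would then have to survive KOt-Bu and t-BuOH.
No stereocentre and no ring closure would be at stake; three steps and two organometallic reagents would go into two unfunctionalised C–C bonds (C3–C4 and C7–C8).

**Plan of the new route**
Feature used: C2–C25 of the acyl chain are an unbranched run of 23 CH2 groups and one CH3, with the ester at C1 as the only functional group and the phenyl ring beyond it. Every inner CH2–CH2 bond therefore joins two primary carbons of like polarity and can be made from two primary alkyl radicals.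
First cut: C8–C9, with a CO2H restored on each carbon. C9–C25 then comes from a C18 fatty acid and C1–C8 from the 2-phenylethyl half-ester of the C9 diacid; the odd C25 chain is (18 − 1) + (9 − 1) carbons.
Second cut: the free carboxyl of that half-ester is traced to C9 of a C9=C10 alkene, so the ester C1–O bond is made first on a mono-acid and the two ends of the diacid never have to be told apart.
Forward: oleic acid 1 and 2-phenylethanol 2 give the oleate 3, oxidative cleavage gives the half-ester 4, and anodic decarboxylative coupling of 4 with stearic acid 5 gives the target 6.
No ring is formed at any stage (the phenyl ring is bought in 2). No organometallic reagent, acrylate or hydrocarbon intermediate occurs, so the conjugate addition, the alkyl–alkyl coupling and the acrylate of the direct plan have no counterpart.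

Key step: step 3

Assumption: oleic acid is taken as the ≥99 % (9Z) grade, free of linoleic acid and of positional isomers, so that cleavage at C9=C10 gives a single C9 half-ester.

Step 1
Reactants: 1 oleic acid ((9Z)-octadec-9-enoic acid), 2 2-phenylethanol
Product: 3 2-phenylethyl (9Z)-octadec-9-enoate (2-phenylethyl oleate)
Conditions: 1 (1.0 equiv), 2 (1.2 equiv), p-TsOH·H2O (1 mol %), toluene, reflux, Dean–Stark, 4 h; aq NaHCO3 wash; excess 2 distilled off (Kugelrohr, 90 °C, 0.5 mbar); silica plug (hexane–EtOAc 95:5)
Reagents that add atoms: none
Why: Fischer esterification driven by azeotropic removal of water; 1 has a single carboxyl group, so no mono/di-ester problem can arise, the isolated Z-alkene should not migrate at 1 mol % acid, and no stereocentre is formed.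

Step 2
Reactants: 3 2-phenylethyl (9Z)-octadec-9-enoate
Product: 4 9-oxo-9-(2-phenylethoxy)nonanoic acid (mono(2-phenylethyl) azelate)
Conditions: 3 (1.0 equiv), NaIO4 (6 equiv), KMnO4 (5 mol %), K2CO3 (1.5 equiv, pH 7.5–8), t-BuOH–H2O (1:1), 25 °C, 16 h; aq HCl to pH 2, EtOAc; nonanoic acid distilled off (Kugelrohr, 110 °C, 0.5 mbar); crystallisation from hexane–Et2O or silica (hexane–EtOAc–AcOH 70:30:1)
Reagents that add atoms: sodium periodate, [Na+].[O-]I(=O)(=O)=O; potassium permanganate, [K+].[O-][Mn](=O)(=O)=O; water, O
Why: Lemieux–von Rudloff oxidation, in which catalytic permanganate oxidises the only C=C bond of 3 and periodate cleaves the oxygenated carbons and regenerates permanganate, so that both alkene carbons end as CO2H with the two new oxygens drawn from the oxidant–water pool; the ester, the saturated chain and the unactivated phenyl ring are inert to the cold, dilute, weakly basic reagent, the half-ester forms as a single constitutional isomer because the ester was in place before the second carboxyl appeared, and no stereocentre is formed.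

Step 3
Reactants: 4 9-oxo-9-(2-phenylethoxy)nonanoic acid, 5 stearic acid (octadecanoic acid)
Product: 6 2-phenylethyl pentacosanoate
Conditions: 4 (1.0 equiv), 5 (3.0 equiv), KOH (5 mol % of total CO2H), MeOH (0.3 M in acid), 50 °C, undivided cell, smooth platinum foil anode and cathode (2 mm gap), constant current 0.25 A cm−2, polarity reversed every 60 s, vigorous stirring, ca. 1.2 F per mol of acid, stopped while the electrolyte is still faintly acidic; AcOH; evaporation, warm hexane, aq K2CO3 wash; silica (hexane, then hexane–Et2O 97:3); recrystallisation from acetone
Reagents that add atoms: none
Why: Mixed Kolbe electrolysis: at a smooth platinum anode at high current density the carboxylates of 4 and 5 are each oxidised by one electron and lose CO2, and the 7-(2-phenylethoxycarbonyl)heptyl and heptadecyl radicals combine in the anode layer to form the C8–C9 bond, while the carboxyl protons are reduced to H2 at the cathode, which keeps the degree of neutralisation constant. The closest known reaction type is the anodic cross-coupling of a fatty acid with an alkyl hydrogen dicarboxylate, the classical chain extension of fatty acids, here with a 2-phenylethyl in place of a methyl ester. No ring is closed and no stereocentre is formed, since C8 and C9 both become CH2. The step needs the radical path over the carbocation (Hofer–Moest) path, which is secured because both radicals are primary and unbranched and carry no α-heteroatom or α-aryl group, the ester and the phenyl ring of 4 lying seven and more atoms from the radical centre. It needs cross- over homo-coupling, which is only statistical, so the cheap acid 5 is used in threefold excess to direct most radicals from 4 into the mixed product, and the two symmetrical by-products (a C34 alkane and a C16 diester) differ from the mono-ester 6 by one ester group each and should separate on silica. It needs the 2-phenylethyl ester to survive methanol, which is secured by keeping the electrolyte on the acid side (5 % neutralisation, electrolysis stopped before the acids are used up, AcOH quench) so that no methoxide builds up.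

**Compound list**
1 | oleic acid, (9Z)-octadec-9-enoic acid | CCCCCCCC/C=C\CCCCCCCC(=O)O | starting material
2 | 2-phenylethanol | OCCc1ccccc1 | starting material
3 | 2-phenylethyl (9Z)-octadec-9-enoate (2-phenylethyl oleate) | CCCCCCCC/C=C\CCCCCCCC(=O)OCCc1ccccc1 | intermediate
4 | 9-oxo-9-(2-phenylethoxy)nonanoic acid (mono(2-phenylethyl) azelate) | OC(=O)CCCCCCCC(=O)OCCc1ccccc1 | intermediate
5 | stearic acid (octadecanoic acid) | CCCCCCCCCCCCCCCCCC(=O)O | starting material
6 | 2-phenylethyl pentacosanoate (achiral) | CCCCCCCCCCCCCCCCCCCCCCCCC(=O)OCCc1ccccc1 | target

Total step count: 3. Longest linear sequence: 3 (1 → 3 → 4 → 6; 5 enters in step 3 as purchased).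

**Steps most likely to fail** (the route has three steps; they are ranked by risk)

Step 3 (mixed Kolbe electrolysis). The two radicals may pair mainly with their own kind, wax may passivate the anode, the 2-phenylethyl ester may exchange with the methanolic electrolyte once it turns basic near the cathode, or the phenyl ring may be oxidised at the anode potential. The fallback replaces radical coupling by a polar olefination. It sets out from 3, which would be ozonised (O3, CH2Cl2, −78 °C; Me2S) to the aldehyde 2-phenylethyl 9-oxononanoate F1 and nonanal. Hexadecyltriphenylphosphonium bromide F2 would be deprotonated with NaN(SiMe3)2 (THF, −78 °C), and the ylide of F2 would convert F1 by a Wittig reaction (−78 °C to rt) into 2-phenylethyl (9Z)-pentacos-9-enoate F3. Hydrogenation of F3 (H2, 1 atm, Pd/C, EtOAc, rt) would come back to the route at 6; the ester C–O bond is homobenzylic and should not be hydrogenolysed.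

Step 2 (oxidative cleavage). The lipophilic ester may be cleaved slowly or incompletely in the aqueous medium, part of the ester may be hydrolysed at pH 8, or nonanoic acid may be removed incompletely and enter the electrolysis as a third acid. The fallback avoids any C=C cleavage. It sets out from 2, which would be heated with a fourfold excess of azelaic acid F4 and p-TsOH·H2O (2 mol %) in toluene under a Dean–Stark trap, so that statistical mono-esterification favours the half-ester. The excess of F4 would crystallise on cooling and be washed out with warm water, the neutral diester would stay in the organic phase when the half-ester is extracted into aq NaHCO3, and the route is rejoined at 4.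

Step 1 (esterification). The acid at reflux may cause the double bond to migrate along the chain, which would move the later cleavage site, or conversion may stay incomplete. The fallback is an irreversible acylation under base. It sets out from 1, which would be converted with oxalyl chloride and a trace of DMF (CH2Cl2, 0 °C to rt) into (9Z)-octadec-9-enoyl chloride F5. The crude F5 would then acylate 2 in the presence of pyridine (CH2Cl2, 0 °C), rejoining the route at 3.

**Further compounds**
F1 | step 3 | 2-phenylethyl 9-oxononanoate | O=CCCCCCCCC(=O)OCCc1ccccc1
F2 | step 3 | hexadecyltriphenylphosphonium bromide | CCCCCCCCCCCCCCCC[P+](c1ccccc1)(c1ccccc1)c1ccccc1.[Br-]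
F3 | step 3 | 2-phenylethyl (9Z)-pentacos-9-enoate | CCCCCCCCCCCCCCC/C=C\CCCCCCCC(=O)OCCc1ccccc1
F4 | step 2 | azelaic acid (nonanedioic acid) | OC(=O)CCCCCCCC(=O)O
F5 | step 1 | (9Z)-octadec-9-enoyl chloride (oleoyl chloride) | CCCCCCCC/C=C\CCCCCCCC(=O)Cl
A1 | direct plan | 2-phenylethyl acrylate | C=CC(=O)OCCc1ccccc1
A2 | direct plan | docos-1-ene | CCCCCCCCCCCCCCCCCCCCC=C
A3 | direct plan | 1-bromooctadecane | CCCCCCCCCCCCCCCCCCBr
A4 | direct plan | but-3-enylmagnesium bromide | C=CCC[Mg]Br
A5 | direct plan | 9-docosyl-9-borabicyclo[3.3.1]nonane (9-docosyl-9-BBN) | CCCCCCCCCCCCCCCCCCCCCCB1C2CCCC1CCC2
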